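The readings were computed with constants of no real substance; scatter was added.

Time first: in this flask, run zeta, substrate's running half-life τ, the time it would take to halve at its current rate, began at 0.824 h over the first reading. Between the last two readings it stood at 15.2 h, far longer.

- zeta: substrate 0.010 M; coupling partner 0.020 M; the very flask that is asked about, followed so far
- flask: substrate 0.010 M; coupling partner 0.0200 M; time 5.0 h

zeta run (percent of the substrate charged)

| time / h | target / % | substrate / % |
|---|---|---|
| 0.417 | 31.1 | 70.4 |
| 1.00 | 44.3 | 57.0 |
| 2.00 | 52.0 | 47.2 |
| 3.00 | 53.9 | 45.1 |

(scatter of a reading: 1 percentage point)

- maple: change nothing and wait 2.5 h more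
- cedar: at 5.0 h add substrate, 50.0% of the amount charged, then wait 2.5 h
- larch: at 5.0 h add coupling partner, 100% of the amount charged, then wait 2.5 h
- oak: at 5.0 h take out 90% of the target then present, then wait 2.5 h

- target that was removed still counts
- additions bring no volume worth counting

* target, in percent of the substrate first charged, at 5.0 h
* the option that brings most further target ("none" if no option brings more than 2 percentage points) (maple / cedar / larch / oak / none)
* target present, with what was taken out counted in, in percent of the substrate first charged, after cedar
* target present, with what was taken out counted in, in percent of the substrate first charged, after larch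

Build the flask up. With the main step by itself, substrate + coupling partner → target at rate kAB (A, B their concentrations), 5.0 h holds 6.07 early half-lives, so target stands near 98.5%. But τ grew 18.4-fold, while the partner counted by target made explains a factor of 1.37.

Now let the partner also consume itself, at rate k′B squared. Time drops out of the ratio of the two rates:

dB/dA = 1 + sB/A, with s = k′/k

Here s, a selectivity factor, is partner lost per substrate converted at equal concentrations. Integrating from charge ratio r = B/A until B reaches zero gives the substrate share σ then left:

σ = [1 + (s − 1)r]^(−1/(s − 1))

Reading s = 3 from the stall, with r = 2.00:

σ = 44.7%

Since s was read from that last reading of 45.1%, the match is no check. This stall share is what I carry. A way back, the remaining addition, could give the same plateau, and I have not separated the two. I commit to partner loss, which puts target near 55.3%. Waiting, cedar and oak supply no partner, so I expect little from them. Larch resets r, and if the added partner is consumed within 2.5 h, target reaches: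

85.8%

The forecast gave 55.3%, best none, 56% after cedar and 56% after larch, saying “I lean towards dead activity”. We part on larch.

The flask gave larch as best, with 82.6% after larch and 59.3% after cedar.

    substrate + coupling partner ⇌ intermediate (K = 39.0 L mol⁻¹, k = 1.60 L mol⁻¹ min⁻¹)
    intermediate → target (k = 1.30 min⁻¹)
    2 coupling partner → homo dimer (k = 2.00 L mol⁻¹ min⁻¹)

Homo dimer had reached 0.00594 M at 0.500 h while target grew through an intermediate at 0.374% of the substrate charged, and coupling partner already stood at 23.3% of its charge. At 5.00 h that limiting reagent stood at 1.03% of its charge, with target at 57.5% and substrate at 42.5% against σ of 44.7%; larch's 82.6% compares with my 85.8%. For the neighbour flask with 0.0060 M of substrate, σ at the same s is 36.1%, and substrate there stood at 36.8% at 5.00 h.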